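**Plan**

1. Numbering follows the target's name: ring C1 (CHOAc), C2 (=CH), C3 (CMe), C4 (C=O), C5 (CHOH), C6 (CH bearing the side chain); side chain C1′–C11′.
2. Retrosynthesis: cut C3′–C4′ (Suzuki–Miyaura; vinyl iodide 16 + vinylboronate 25), remove the C5 hydroxyl and the C1 acetoxy group, then cut the ring bonds C2=C3 and C5–C6 together.
3. Enabling feature: the ring is a 2-methylcyclohex-2-en-1-one (carvone type). C3 and C5 are the two α-carbons of the C4 ketone, and C6 is β to an aldehyde-level C2, which is a 1,5-dicarbonyl retron. A β-keto ester (C3–C4–C5) and an enal (C2–C1–C6) therefore give both bonds in one Michael/aldol-condensation annulation.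
4. Forward: iodo-dienal 6 (steps 1–3), amine-catalysed [3+3] annulation to enone 10 (step 4, the only ring formation), oxygenation at C1 and C5 (steps 5–8), then coupling with side chain 25, made in six steps from methyl (S)-3-hydroxy-2-methylpropanoate (steps 9–15).
5. Stereochemistry: C6 from the chiral amine catalyst in step 4; C1 from peracid attack anti to the C6 substituent, then Mitsunobu inversion; C5 from enolate oxidation anti to C6 (also the thermodynamic epimer); C6′ from the chiral-pool ester; 2′E from syn-carboalumination, 4′E from Takai–Utimoto olefination, 7′Z from a salt-free Wittig reaction.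

Key step: step 4

Remark: the facial sense of the (R)-diarylprolinol silyl ether is taken from its established conjugate additions of carbon nucleophiles to (E)-enals; if addition to 6 had the opposite sense, the (S)-catalyst would be used with no other change.

**Route**

Step 1
Reactants: 1 prop-2-yn-1-ol
Product: 3 (E)-3-iodo-2-methylprop-2-en-1-ol, via alkenylalane 2 (not isolated)
Conditions: Me3Al (3 equiv), Cp2ZrCl2 (25 mol %), CH2Cl2, 0 °C to rt; then I2, THF, −30 to 0 °C; aq. K2CO3
Reagents that add atoms: trimethylaluminium, C[Al](C)C; iodine, II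
Why: Zirconium-catalysed carboalumination (Negishi carboalumination) adds methyl and aluminium syn across the alkyne with methyl on the internal carbon, and iodinolysis of the carbon–aluminium bond with retention fixes the 2′E geometry.

Step 2
Reactants: 3 (E)-3-iodo-2-methylprop-2-en-1-ol
Product: 4 (E)-3-iodo-2-methylprop-2-enal
Conditions: activated MnO2 (15 equiv), CH2Cl2, rt
Reagents that add atoms: none
Why: MnO2 oxidation is selective for allylic alcohols and should leave the vinyl iodide and the alkene geometry untouched.

Step 3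
Reactants: 4 (E)-3-iodo-2-methylprop-2-enal; 5 (triphenylphosphoranylidene)acetaldehyde
Product: 6 (2E,4E)-5-iodo-4-methylpenta-2,4-dienal
Conditions: toluene, 80 °C (1.05 equiv of 5)
Reagents that add atoms: none
Why: Wittig reaction of the stabilised formylmethylene ylide should give the (E)-enal, and the less conjugated aldehyde 4 is more electrophilic than product 6, which limits double homologation.

Step 4
Reactants: 6 (2E,4E)-5-iodo-4-methylpenta-2,4-dienal; 7 tert-butyl 3-oxopentanoate
Product: 10 (S)-5-[(E)-1-iodoprop-1-en-2-yl]-2-methylcyclohex-2-en-1-one, via Michael adduct 8 (not isolated), via cyclohexenone ester 9 (not isolated)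
Conditions: (R)-2-{bis[3,5-bis(trifluoromethyl)phenyl][(trimethylsilyl)oxy]methyl}pyrrolidine (10 mol %), toluene, rt; then TsOH·H2O (20 mol %), 80 °C
Reagents that add atoms: none
Why: The amine condenses with 6 to an (E)-iminium ion whose β-carbon (future C6) is attacked by the enol of 7 through its C2 carbon (future C5), giving after hydrolysis the 1,5-keto aldehyde 8; acid then drives intramolecular aldol addition of the ethyl-ketone CH2 (future C3) to the aldehyde (future C2), dehydration to enone ester 9, and loss of isobutene and CO2. The closest known reaction type is the amine-catalysed Michael/aldol-condensation (Robinson-type) annulation of β-keto esters with enals with dealkoxycarbonylation in the same pot. The ring closes in a 6-(enolendo)-exo-trig aldol mode, the only alternatives being four-membered. C6 is the one new stereocentre that survives; it is set in the Michael step, where the diarylsiloxymethyl arm of the catalyst blocks one face of the s-trans iminium ion, while the centre next to the ester is lost on decarboxylation. The step needs 1,4- rather than 1,6-addition and no substitution at the iodine-bearing carbon, which the larger LUMO coefficient at the iminium β-carbon and the γ-methyl/δ-iodo substitution of the diene terminus should secure. The tert-butyl ester is the activating group for C5 and leaves in the same operation.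

Step 5
Reactants: 10 (S)-5-[(E)-1-iodoprop-1-en-2-yl]-2-methylcyclohex-2-en-1-one
Product: 11 (R)-5-[(E)-1-iodoprop-1-en-2-yl]-2-methylcyclohexa-1,3-dien-1-yl acetate
Conditions: isopropenyl acetate (solvent), TsOH·H2O (5 mol %), 90 °C, acetone distilled off
Reagents that add atoms: isopropenyl acetate, CC(=C)OC(C)=O
Why: Acid-catalysed enol acetylation under equilibrating conditions should give the linearly conjugated dienyl acetate (proton loss from C1), the thermodynamic enol ester of a 2-cyclohexenone; C6 is not enolisable and keeps its configuration.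

Step 6
Reactants: 11 (R)-5-[(E)-1-iodoprop-1-en-2-yl]-2-methylcyclohexa-1,3-dien-1-yl acetate
Product: 13 (4R,5S)-4-hydroxy-5-[(E)-1-iodoprop-1-en-2-yl]-2-methylcyclohex-2-en-1-one, via epoxide 12 (not isolated)
Conditions: mCPBA (1.1 equiv), NaHCO3, CH2Cl2/H2O, 0 °C
Reagents that add atoms: 3-chloroperbenzoic acid, OOC(=O)c1cccc(Cl)c1
Why: The peracid should epoxidise the terminal, more accessible double bond of the dienyl acetate anti to the adjacent C6 substituent, and epoxide 12 opens with push from the enol acetate and hydrolytic loss of the acetyl group (vinylogous Rubottom oxidation) to the trans γ-hydroxy enone; the electron-poor iodoalkene should not react.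

Step 7
Reactants: 13 (4R,5S)-4-hydroxy-5-[(E)-1-iodoprop-1-en-2-yl]-2-methylcyclohex-2-en-1-one
Product: 14 (1S,6S)-6-[(E)-1-iodoprop-1-en-2-yl]-3-methyl-4-oxocyclohex-2-en-1-yl acetate
Conditions: PPh3, DIAD, AcOH, toluene, 0 °C to rt
Reagents that add atoms: acetic acid, CC(=O)O
Why: Mitsunobu esterification displaces the activated allylic hydroxyl by acetate with SN2 inversion, so the trans alcohol becomes the required cis C1 acetate in the same step that installs the ester.

Step 8
Reactants: 14 (1S,6S)-6-[(E)-1-iodoprop-1-en-2-yl]-3-methyl-4-oxocyclohex-2-en-1-yl acetate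
Product: 16 (1S,5R,6R)-5-hydroxy-6-[(E)-1-iodoprop-1-en-2-yl]-3-methyl-4-oxocyclohex-2-en-1-yl acetate, via sodium enolate 15 (not isolated)
Conditions: NaN(SiMe3)2 (1.1 equiv), THF, −78 °C; then 2-(phenylsulfonyl)-3-phenyloxaziridine, −78 °C; aq. NH4Cl
Reagents that add atoms: 2-(phenylsulfonyl)-3-phenyloxaziridine, O=S(=O)(N1OC1c1ccccc1)c1ccccc1
Why: Kinetic deprotonation of the only ketone α′-CH2 (C5) gives the cross-conjugated enolate 15, which takes oxygen from the oxaziridine (enolate hydroxylation) anti to the C6 substituent; the trans ketol is also the thermodynamic epimer, because a cis hydroxyl would be 1,3-diaxial to the pseudoaxial acetate.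

Step 9
Reactants: 17 methyl (S)-3-hydroxy-2-methylpropanoate
Product: 18 methyl (S)-3-[(tert-butyldimethylsilyl)oxy]-2-methylpropanoate
Conditions: TBSCl, imidazole, DMF, rt
Reagents that add atoms: tert-butyldimethylsilyl chloride, CC(C)(C)[Si](C)(C)Cl
Why: Standard silylation protects the primary alcohol through reduction and olefination without touching the stereocentre.

Step 10
Reactants: 18 methyl (S)-3-[(tert-butyldimethylsilyl)oxy]-2-methylpropanoate
Product: 19 (S)-3-[(tert-butyldimethylsilyl)oxy]-2-methylpropanal
Conditions: i-Bu2AlH (1.05 equiv), CH2Cl2, −78 °C; aq. potassium sodium tartrate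
Reagents that add atoms: none
Why: Low-temperature half-reduction of the ester stops at the aluminium hemiacetal, which releases the aldehyde on work-up without base that could epimerise the α-centre.

Step 11
Reactants: 19 (S)-3-[(tert-butyldimethylsilyl)oxy]-2-methylpropanal; 20 (3-methylbutyl)triphenylphosphonium bromide
Product: 22 tert-butyl{[(2R,3Z)-2,6-dimethylhept-3-en-1-yl]oxy}dimethylsilane, via ylide 21 (not isolated)
Conditions: NaN(SiMe3)2, THF, 0 °C; then 19, −78 °C to rt
Reagents that add atoms: none
Why: The non-stabilised ylide under salt-free conditions reacts through the kinetically favoured cis-oxaphosphetane (Wittig reaction) to give the 7′Z alkene, and the cold, fast addition should spare the α-stereocentre.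

Step 12
Reactants: 22 tert-butyl{[(2R,3Z)-2,6-dimethylhept-3-en-1-yl]oxy}dimethylsilane
Product: 23 (2R,3Z)-2,6-dimethylhept-3-en-1-ol
Conditions: TBAF, THF, 0 °C to rt
Reagents that add atoms: none
Why: Fluoride cleaves the silyl ether, and nothing else in the molecule is sensitive to fluoride or mild base.

Step 13
Reactants: 23 (2R,3Z)-2,6-dimethylhept-3-en-1-ol
Product: 24 (2R,3Z)-2,6-dimethylhept-3-enal
Conditions: Dess–Martin periodinane, NaHCO3, CH2Cl2, 0 °C; used without purification
Reagents that add atoms: none
Why: The buffered, near-neutral Dess–Martin oxidation should give the α-chiral β,γ-unsaturated aldehyde without epimerisation or conjugation, provided it is carried on at once.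

Step 14
Reactants: 24 (2R,3Z)-2,6-dimethylhept-3-enal
Product: 25 2-[(1E,3S,4Z)-3,7-dimethylocta-1,4-dien-1-yl]-4,4,5,5-tetramethyl-1,3,2-dioxaborolane
Conditions: CrCl2 (8 equiv), Cl2CHBpin (2 equiv), LiI (4 equiv), THF, rt
Reagents that add atoms: 2-(dichloromethyl)-4,4,5,5-tetramethyl-1,3,2-dioxaborolane, CC1(C)OB(C(Cl)Cl)OC1(C)C
Why: Takai–Utimoto olefination with the geminal dichromium reagent formed from Cl2CHBpin should convert the aldehyde into the (E)-alkenylboronate under non-basic conditions that preserve the allylic stereocentre and the Z alkene.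

Step 15
Reactants: 16 (1S,5R,6R)-5-hydroxy-6-[(E)-1-iodoprop-1-en-2-yl]-3-methyl-4-oxocyclohex-2-en-1-yl acetate; 25 2-[(1E,3S,4Z)-3,7-dimethylocta-1,4-dien-1-yl]-4,4,5,5-tetramethyl-1,3,2-dioxaborolane
Product: 26 (1S,5R,6R)-6-[(2E,4E,6R,7Z)-6,10-dimethylundeca-2,4,7-trien-2-yl]-5-hydroxy-3-methyl-4-oxocyclohex-2-en-1-yl acetate
Conditions: Pd(PPh3)4 (10 mol %), TlOEt (1.5 equiv), THF/H2O (3:1), rt, degassed, dark
Reagents that add atoms: none
Why: Suzuki–Miyaura coupling of an alkenyl iodide with an alkenylboronate proceeds with retention at both partners and should give the 2′E,4′E diene; the fast room-temperature thallium ethoxide protocol is chosen to spare the acetate and the α-ketol.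

**Compound list**

1 | prop-2-yn-1-ol | C#CCO | starting material
2 | {(E)-3-[(dimethylalumanyl)oxy]-2-methylprop-1-en-1-yl}dimethylalumane | C[Al](C)OC/C(C)=C/[Al](C)C | intermediate
3 | (E)-3-iodo-2-methylprop-2-en-1-ol | OC/C(C)=C/I | intermediate
4 | (E)-3-iodo-2-methylprop-2-enal | O=C/C(C)=C/I | intermediate
5 | (triphenylphosphoranylidene)acetaldehyde | O=CC=P(c1ccccc1)(c1ccccc1)c1ccccc1 | starting material
6 | (2E,4E)-5-iodo-4-methylpenta-2,4-dienal | O=C/C=C/C(C)=C/I | intermediate
7 | tert-butyl 3-oxopentanoate | CCC(=O)CC(=O)OC(C)(C)C | starting material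
8 | tert-butyl (3S,4E)-5-iodo-4-methyl-3-(2-oxoethyl)-2-propanoylpent-4-enoate (both epimers at C2, a centre lost later) | CCC(=O)C(C(=O)OC(C)(C)C)[C@H](CC=O)/C(C)=C/I | intermediate
9 | tert-butyl (6S)-6-[(E)-1-iodoprop-1-en-2-yl]-3-methyl-2-oxocyclohex-3-ene-1-carboxylate (both epimers at C1, a centre lost later) | C1C=C(C)C(=O)C(C(=O)OC(C)(C)C)[C@H]1/C(C)=C/I | intermediate
10 | (S)-5-[(E)-1-iodoprop-1-en-2-yl]-2-methylcyclohex-2-en-1-one | C1C=C(C)C(=O)C[C@H]1/C(C)=C/I | intermediate
11 | (R)-5-[(E)-1-iodoprop-1-en-2-yl]-2-methylcyclohexa-1,3-dien-1-yl acetate | CC(=O)OC1=C(C)C=C[C@@H](C1)/C(C)=C/I | intermediate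
12 | 3,4-epoxide of 11, oxirane oxygen anti to the iodopropenyl group | CC(=O)OC1=C(C)[C@H]2O[C@H]2[C@@H](C1)/C(C)=C/I | intermediate
13 | (4R,5S)-4-hydroxy-5-[(E)-1-iodoprop-1-en-2-yl]-2-methylcyclohex-2-en-1-one | O[C@@H]1C=C(C)C(=O)C[C@H]1/C(C)=C/I | intermediate
14 | (1S,6S)-6-[(E)-1-iodoprop-1-en-2-yl]-3-methyl-4-oxocyclohex-2-en-1-yl acetate | CC(=O)O[C@H]1C=C(C)C(=O)C[C@H]1/C(C)=C/I | intermediate
15 | sodium enolate of 14 (enolate across C4–C5 of the target numbering) | CC(=O)O[C@H]1C=C(C)C(O[Na])=C[C@H]1/C(C)=C/I | intermediate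
16 | (1S,5R,6R)-5-hydroxy-6-[(E)-1-iodoprop-1-en-2-yl]-3-methyl-4-oxocyclohex-2-en-1-yl acetate | CC(=O)O[C@H]1C=C(C)C(=O)[C@H](O)[C@H]1/C(C)=C/I | intermediate
17 | methyl (S)-3-hydroxy-2-methylpropanoate | OC[C@H](C)C(=O)OC | starting material
18 | methyl (S)-3-[(tert-butyldimethylsilyl)oxy]-2-methylpropanoate | CC(C)(C)[Si](C)(C)OC[C@H](C)C(=O)OC | intermediate
19 | (S)-3-[(tert-butyldimethylsilyl)oxy]-2-methylpropanal | CC(C)(C)[Si](C)(C)OC[C@H](C)C=O | intermediate
20 | (3-methylbutyl)triphenylphosphonium bromide | CC(C)CC[P+](c1ccccc1)(c1ccccc1)c1ccccc1.[Br-] | starting material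
21 | (3-methylbutylidene)triphenylphosphorane | CC(C)CC=P(c1ccccc1)(c1ccccc1)c1ccccc1 | intermediate
22 | tert-butyl{[(2R,3Z)-2,6-dimethylhept-3-en-1-yl]oxy}dimethylsilane | CC(C)(C)[Si](C)(C)OC[C@H](C)/C=C\CC(C)C | intermediate
23 | (2R,3Z)-2,6-dimethylhept-3-en-1-ol | OC[C@H](C)/C=C\CC(C)C | intermediate
24 | (2R,3Z)-2,6-dimethylhept-3-enal | O=C[C@H](C)/C=C\CC(C)C | intermediate
25 | 2-[(1E,3S,4Z)-3,7-dimethylocta-1,4-dien-1-yl]-4,4,5,5-tetramethyl-1,3,2-dioxaborolane | CC1(C)OB(/C=C/[C@H](C)/C=C\CC(C)C)OC1(C)C | intermediate
26 | (1S,5R,6R)-6-[(2E,4E,6R,7Z)-6,10-dimethylundeca-2,4,7-trien-2-yl]-5-hydroxy-3-methyl-4-oxocyclohex-2-en-1-yl acetate | CC(=O)O[C@H]1C=C(C)C(=O)[C@H](O)[C@H]1/C(C)=C/C=C/[C@H](C)/C=C\CC(C)C | target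

**Step count and risks**

Total steps: 15. Longest linear sequence: 9 (steps 1–8 and 15); steps 9–14 are the six-step side-chain branch.

Steps most likely to fail:

Step 5. Enol acetylation under acid may give the cross-conjugated dienyl acetate (proton loss from C5 instead of C1), or the acid may move double bonds towards an aromatic ring.

Step 7. The activated allylic alcohol may lose a proton instead of being substituted (elimination to a dienone that tautomerises to a phenol), or substitution syn to the C6 substituent may be too slow. The fallback sets out from 13 and returns at 14. Alcohol 13 is oxidised with Dess–Martin periodinane to the ene-dione F1. This is reduced under reagent control with 2-methyl-CBS-oxazaborolidine (the enantiomer that furnishes F2) and BH3·SMe2 (Corey–Bakshi–Shibata reduction, the alkenyl arm acting as the large group) to the cis alcohol (4S,5S)-4-hydroxy-5-[(E)-1-iodoprop-1-en-2-yl]-2-methylcyclohex-2-en-1-one F2. Acetylation with retention (Ac2O, pyridine, DMAP) then gives 14.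

Step 15. Ethoxide-mediated cleavage of the allylic acetate, or base-induced isomerisation or oxidation of the α-ketol, may compete with transmetalation. The fallback sets out from 14 and 25 and returns at 26. The ketol-free iodide 14 is coupled with 25 under the same palladium conditions to (1S,6S)-6-[(2E,4E,6R,7Z)-6,10-dimethylundeca-2,4,7-trien-2-yl]-3-methyl-4-oxocyclohex-2-en-1-yl acetate F3. The C5 hydroxyl is then introduced last by the enolate oxidation of step 8 (NaN(SiMe3)2, then the oxaziridine, THF, −78 °C), which gives 26.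

Further compounds
F1 | step 7 | (5S)-5-[(E)-1-iodoprop-1-en-2-yl]-2-methylcyclohex-2-ene-1,4-dione | O=C1C=C(C)C(=O)C[C@H]1/C(C)=C/I
F2 | step 7 | (4S,5S)-4-hydroxy-5-[(E)-1-iodoprop-1-en-2-yl]-2-methylcyclohex-2-en-1-one | O[C@H]1C=C(C)C(=O)C[C@H]1/C(C)=C/I
F3 | step 15 | (1S,6S)-6-[(2E,4E,6R,7Z)-6,10-dimethylundeca-2,4,7-trien-2-yl]-3-methyl-4-oxocyclohex-2-en-1-yl acetate | CC(=O)O[C@H]1C=C(C)C(=O)C[C@H]1/C(C)=C/C=C/[C@H](C)/C=C\CC(C)C
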